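**Plan**

Numbering: C1 is the quaternary carbinol, C7 its CH2O carbon, C2 the carbinol next to C3H2–C4H2, C5 the benzoyloxy carbon, C6 the carbinol between C5 and C1. The C2 and C6 oxygens both stand on the ring face that carries C7, so the C2–C1–C6 part of the cyclohexane hides a mirror plane and the ring maps onto an achiral 1-alkoxy-1-(hydroxymethyl)cyclohexa-2,5-diene with two enantiotopic alkenes.
Cuts, last bond first: benzyl–O at C1 and benzoyl–O at C7; C2–O and C3–H (hydration of C2=C3 through a C7–O–Si tether); C5–OBz (benzoate opening of an oxirane); the C5–O and C6–O oxirane bonds (asymmetric directed epoxidation); then the C1–O bond and the ring hydrogens, back to benzoic acid and benzyl bromide.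
Forward: the carbocycle is the ring of benzoic acid after Birch reduction. C1 is hydroxylated through the ester enolate and benzylated, the ester is reduced to the directing CH2OH, the C5–C6 oxirane is closed and then opened, C2=C3 is hydrated through a transient oxasilolane, and C7 benzoylation and debenzylation finish the route.
Stereochemistry: the chiral ligand on vanadium chooses the alkene and the bound C7 hydroxyl the face, which fixes C1, C5 and C6 in one step; SN2 opening inverts C5; the silicon tether places the C2 oxygen cis to C7.

Key step: step 6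

Assumption: the (1R,2R)-configured bishydroxamic acid is taken to select the alkene that becomes C5–C6 of 10; the sense of induction has to be confirmed on the first run, and if it is the opposite the (1S,2S)-ligand is used with nothing else changed.
Naming: ring compounds 11 to 16 carry the route numbering given above.

**Route**

Step 1
Reactants: 1 benzoic acid
Product: 2 cyclohexa-2,5-diene-1-carboxylic acid
Conditions: Na, liquid NH3, EtOH, −78 °C; NH4Cl; aq. HCl
Reagents that add atoms: none
Why: Birch reduction of the benzoate salt places the two hydrogens at the ipso and para carbons, which gives the unconjugated 2,5-diene acid.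

Step 2
Reactants: 2 cyclohexa-2,5-diene-1-carboxylic acid
Product: 3 methyl cyclohexa-2,5-diene-1-carboxylate
Conditions: MeI, K2CO3, DMF, rt
Reagents that add atoms: iodomethane, CI
Why: SN2 O-methylation of the carboxylate forms the ester under a carbonate base that is too weak to move the skipped diene into conjugation.

Step 3
Reactants: 3 methyl cyclohexa-2,5-diene-1-carboxylate
Product: 5 methyl 1-hydroxycyclohexa-2,5-diene-1-carboxylate, via potassium dienolate 4 (not isolated)
Conditions: KN(SiMe3)2, THF, −78 °C; then 2-(benzenesulfonyl)-3-phenyloxaziridine, −78 °C; aq. NH4Cl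
Reagents that add atoms: 2-(benzenesulfonyl)-3-phenyloxaziridine, O=S(=O)(N1OC1c1ccccc1)c1ccccc1
Why: Electrophilic enolate hydroxylation by an N-sulfonyloxaziridine (Davis oxidation) should take place at the alpha carbon C1, where this cross-conjugated dienolate also reacts in Birch-type alkylations, so the two alkenes stay out of conjugation.

Step 4
Reactants: 5 methyl 1-hydroxycyclohexa-2,5-diene-1-carboxylate; 6 benzyl bromide
Product: 8 methyl 1-(benzyloxy)cyclohexa-2,5-diene-1-carboxylate, via sodium alkoxide 7 (not isolated)
Conditions: NaH, THF/DMF, 0 °C; then BnBr, Bu4NI (cat.), 0 °C to rt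
Reagents that add atoms: none
Why: Williamson etherification of the tertiary alkoxide with a reactive benzylic halide runs under base only, so the acid-triggered dehydration of the doubly allylic carbinol to methyl benzoate is avoided.

Step 5
Reactants: 8 methyl 1-(benzyloxy)cyclohexa-2,5-diene-1-carboxylate
Product: 9 [1-(benzyloxy)cyclohexa-2,5-dien-1-yl]methanol
Conditions: LiAlH4, Et2O, 0 °C; then H2O
Reagents that add atoms: none
Why: LiAlH4 reduction of the ester gives the primary alcohol that will carry the catalyst, while the ether and the isolated alkenes are inert to hydride and the basic work-up spares the acid-labile doubly allylic ether.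

Step 6
Reactants: 9 [1-(benzyloxy)cyclohexa-2,5-dien-1-yl]methanol
Product: 10 [(1S,2R,6S)-2-(benzyloxy)-7-oxabicyclo[4.1.0]hept-3-en-2-yl]methanol
Conditions: VO(OiPr)3 (2 mol%), (1R,2R)-N,N'-dihydroxy-N,N'-bis(diphenylacetyl)cyclohexane-1,2-diamine (4 mol%), cumene hydroperoxide (1.0 equiv), toluene, 0 °C to rt
Reagents that add atoms: cumene hydroperoxide, CC(C)(OO)c1ccccc1
Why: The C7 alkoxide and the cumyl peroxide both bind the pentavalent vanadium centre held by the bishydroxamate, and the electrophilic peroxide oxygen is passed to an alkene inside this complex. The closest known reaction type is the asymmetric epoxidation of homoallylic alcohols with VO(OiPr)3 and chiral bishydroxamic acids, a catalyst class also used to desymmetrise meso dienyl carbinols, and it parallels the substrate-controlled epoxidation of cyclic homoallylic alcohols with VO(acac)2 and t-BuOOH. The oxirane (C5, C6 and the new oxygen) closes by concerted [2+1] oxygen-atom transfer, both C–O bonds forming on the same alkene face in one step. C5 and C6 are set relative to C1 by the one-carbon C1–C7 tether, which lets the metal reach only the face cis to C7, and the absolute configuration of C1, C5 and C6 is set together by the ligand, which decides which of the two enantiotopic alkenes is oxidised. The step needs face selection, alkene selection and a stop after one oxygen transfer: the tether gives the first, the ligand the second and the limiting hydroperoxide the third, and any further epoxidation should consume mainly the minor enantiomer, whose remaining alkene is the one the catalyst prefers, so that the enantiomeric purity of 10 rises at the cost of some meso bis-epoxide. The C1 oxygen is kept as an ether because a free tertiary hydroxyl, allylic to both alkenes, would bind the metal and send oxygen to the opposite face.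

Step 7
Reactants: 10 [(1S,2R,6S)-2-(benzyloxy)-7-oxabicyclo[4.1.0]hept-3-en-2-yl]methanol; 1 benzoic acid
Product: 11 (1R,5R,6S)-1-(benzyloxy)-6-hydroxy-1-(hydroxymethyl)cyclohex-2-en-5-yl benzoate
Conditions: PhCO2H (3 equiv), PhCO2Cs (0.3 equiv), DMF, 70 °C
Reagents that add atoms: none
Why: SN2 epoxide opening by carboxylate in a benzoic acid buffer should go to C5, which is flanked by a CH2 group, and not to the neopentyl-like C6, and inversion at C5 puts the benzoate trans to the C6 hydroxyl and cis to the C1 oxygen.

Step 8
Reactants: 11 (1R,5R,6S)-1-(benzyloxy)-6-hydroxy-1-(hydroxymethyl)cyclohex-2-en-5-yl benzoate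
Product: 14 (1S,2R,5R,6S)-1-(benzyloxy)-2,6-dihydroxy-1-(hydroxymethyl)cyclohexan-5-yl benzoate, via bis(dimethylsilyl) ether 12 (not isolated), via cis-fused oxasilolane 13 (not isolated)
Conditions: (HMe2Si)2NH, 60 °C, then evaporate; Pt2[(CH2=CHSiMe2)2O]3 (0.5 mol%), toluene, 60 °C; then 30% H2O2, KF, KHCO3, THF/MeOH, rt
Reagents that add atoms: hydrogen peroxide, OO
Why: Intramolecular hydrosilylation followed by Tamao–Fleming oxidation: the Si–H held on the C7 oxygen adds in the 5-exo sense, silicon to C2 and hydrogen to C3 on the face of C7, and the C–Si bond is oxidised with retention, so the C2 hydroxyl ends up cis to C7, while silylation of the C6 hydroxyl prevents dehydrogenative O–Si ring closure and its own 5-exo mode would lead to the same carbon and face.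

Step 9
Reactants: 14 (1S,2R,5R,6S)-1-(benzyloxy)-2,6-dihydroxy-1-(hydroxymethyl)cyclohexan-5-yl benzoate
Product: 15 [(1S,2R,5R,6S)-5-(benzoyloxy)-1-(benzyloxy)-2,6-dihydroxycyclohexyl]methyl benzoate
Conditions: BzCl (1.05 equiv), pyridine, CH2Cl2, −20 °C
Reagents that add atoms: benzoyl chloride, O=C(Cl)c1ccccc1
Why: Selective acylation of the primary alcohol at low temperature should work because the two secondary hydroxyls flank the fully substituted C1 and react much more slowly.

Step 10
Reactants: 15 [(1S,2R,5R,6S)-5-(benzoyloxy)-1-(benzyloxy)-2,6-dihydroxycyclohexyl]methyl benzoate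
Product: 16 [(1S,2R,5R,6S)-5-(benzoyloxy)-1,2,6-trihydroxycyclohexyl]methyl benzoate
Conditions: H2 (1 atm), Pd(OH)2/C, EtOAc, rt
Reagents that add atoms: none
Why: Hydrogenolysis of the benzyl ether over Pd(OH)2/C frees the tertiary C1 hydroxyl under neutral conditions that leave alkyl benzoates and all four stereocentres untouched.

**Compound list**

1 | benzoic acid | OC(=O)c1ccccc1 | starting material
2 | cyclohexa-2,5-diene-1-carboxylic acid | OC(=O)C1C=CCC=C1 | intermediate
3 | methyl cyclohexa-2,5-diene-1-carboxylate | COC(=O)C1C=CCC=C1 | intermediate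
4 | potassium dienolate of 3 (not isolated) | COC([O-])=C1C=CCC=C1.[K+] | intermediate
5 | methyl 1-hydroxycyclohexa-2,5-diene-1-carboxylate | COC(=O)C1(O)C=CCC=C1 | intermediate
6 | benzyl bromide | BrCc1ccccc1 | starting material
7 | sodium alkoxide of 5 (not isolated) | COC(=O)C1([O-])C=CCC=C1.[Na+] | intermediate
8 | methyl 1-(benzyloxy)cyclohexa-2,5-diene-1-carboxylate | COC(=O)C1(OCc2ccccc2)C=CCC=C1 | intermediate
9 | [1-(benzyloxy)cyclohexa-2,5-dien-1-yl]methanol (achiral) | OCC1(OCc2ccccc2)C=CCC=C1 | intermediate
10 | [(1S,2R,6S)-2-(benzyloxy)-7-oxabicyclo[4.1.0]hept-3-en-2-yl]methanol (oxirane cis to CH2OH) | OC[C@]1(OCc2ccccc2)C=CC[C@@H]2O[C@H]12 | intermediate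
11 | (1R,5R,6S)-1-(benzyloxy)-6-hydroxy-1-(hydroxymethyl)cyclohex-2-en-5-yl benzoate (C6 hydroxyl cis to C7, C5 benzoate trans to it) | OC[C@]1(OCc2ccccc2)C=CC[C@@H](OC(=O)c2ccccc2)[C@@H]1O | intermediate
12 | bis(dimethylsilyl) ether of 11 at the C6 and C7 oxygens (not isolated) | C[SiH](C)OC[C@]1(OCc2ccccc2)C=CC[C@@H](OC(=O)c2ccccc2)[C@@H]1O[SiH](C)C | intermediate
13 | oxasilolane with the ring C7–O–SiMe2–C2 cis-fused to the cyclohexane (silicon on the C7 face), C6 O-dimethylsilyl, C5 benzoate, C1 benzyl ether; (1R,2R,5R,6S) (not isolated) | C[Si]1(C)OC[C@]2(OCc3ccccc3)[C@H]1CC[C@@H](OC(=O)c1ccccc1)[C@@H]2O[SiH](C)C | intermediate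
14 | (1S,2R,5R,6S)-1-(benzyloxy)-2,6-dihydroxy-1-(hydroxymethyl)cyclohexan-5-yl benzoate | OC[C@]1(OCc2ccccc2)[C@H](O)CC[C@@H](OC(=O)c2ccccc2)[C@@H]1O | intermediate
15 | [(1S,2R,5R,6S)-5-(benzoyloxy)-1-(benzyloxy)-2,6-dihydroxycyclohexyl]methyl benzoate | O=C(OC[C@]1(OCc2ccccc2)[C@H](O)CC[C@@H](OC(=O)c2ccccc2)[C@@H]1O)c1ccccc1 | intermediate
16 | [(1S,2R,5R,6S)-5-(benzoyloxy)-1,2,6-trihydroxycyclohexyl]methyl benzoate | O=C(OC[C@]1(O)[C@H](O)CC[C@@H](OC(=O)c2ccccc2)[C@@H]1O)c1ccccc1 | target

**Count and risks**

Total steps: 10. Longest linear sequence: 10 steps, from benzoic acid 1 to 16.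

Step 6. What may go wrong: weak discrimination between the two enantiotopic alkenes, continued oxygen transfer to the second alkene (meso bis-epoxide), or hydrogen abstraction at the doubly allylic C4 followed by aromatisation. The fallback sets out from 9 and replaces catalyst control by resolution. Epoxidation under substrate control only (VO(acac)2 cat., t-BuOOH, toluene, 0 °C) should still deliver oxygen cis to C7 and give 10 together with its enantiomer [(1R,2S,6R)-2-(benzyloxy)-7-oxabicyclo[4.1.0]hept-3-en-2-yl]methanol F1. The mixture is esterified with (S)-2-methoxy-2-phenylacetic acid (DCC, DMAP, CH2Cl2) to the (2S)-2-methoxy-2-phenylacetate of 10 F2 and the (2S)-2-methoxy-2-phenylacetate of the enantiomer F3, which are diastereomers and are separated by chromatography or crystallisation. Methanolysis of F2 (K2CO3, MeOH, rt) comes back to the route at 10.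

Step 8. What may go wrong: migration of the double bond by a platinum hydride before the C–Si bond forms, 6-endo delivery from the silane on the C6 oxygen, or migration or loss of the C5 benzoate in the basic peroxide medium. The fallback sets out from 11 and hydrates the alkene through an epoxide. Hydroxyl-directed epoxidation (VO(acac)2 cat., t-BuOOH, CH2Cl2, 0 °C), steered by the C6 and C7 hydroxyls, should give the 2,3-epoxide on the C7 face F4. PhSeNa (from PhSeSePh and NaBH4, EtOH, 0 °C) should open it at C3, the carbon away from the quaternary centre, to the C3 phenylselanyl C2 alcohol F5. Bu3SnH with AIBN (toluene, 80 °C) then replaces selenium by hydrogen and comes back to the route at 14.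

Step 3. What may go wrong: oxygen transfer to C3 or C5 of the dienolate, addition of the product alkoxide to the sulfonimine by-product, or dehydration of the doubly allylic carbinol to methyl benzoate during work-up. The fallback sets out from 3 and installs the oxygen as an ester. Dienolate 4 is treated with dibenzoyl peroxide (THF, −78 °C) to give methyl 1-(benzoyloxy)cyclohexa-2,5-diene-1-carboxylate F6, a neutral product that forms no alkoxide in the flask. Brief methanolysis (K2CO3, MeOH, 0 °C) comes back to the route at 5.

**Further compounds**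

F1 | step 6 | [(1R,2S,6R)-2-(benzyloxy)-7-oxabicyclo[4.1.0]hept-3-en-2-yl]methanol (enantiomer of 10) | OC[C@@]1(OCc2ccccc2)C=CC[C@H]2O[C@@H]12
F2 | step 6 | [(1S,2R,6S)-2-(benzyloxy)-7-oxabicyclo[4.1.0]hept-3-en-2-yl]methyl (2S)-2-methoxy-2-phenylacetate | CO[C@H](C(=O)OC[C@]1(OCc2ccccc2)C=CC[C@@H]2O[C@H]12)c1ccccc1
F3 | step 6 | [(1R,2S,6R)-2-(benzyloxy)-7-oxabicyclo[4.1.0]hept-3-en-2-yl]methyl (2S)-2-methoxy-2-phenylacetate | CO[C@H](C(=O)OC[C@@]1(OCc2ccccc2)C=CC[C@H]2O[C@@H]12)c1ccccc1
F4 | step 8 | 2,3-epoxide of 11 with the oxirane on the C7 face (C1 benzyl ether, C5 benzoate, C6 and C7 hydroxyls) | OC[C@]1(OCc2ccccc2)[C@@H]2O[C@@H]2C[C@@H](OC(=O)c2ccccc2)[C@@H]1O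
F5 | step 8 | C3 phenylselanyl C2 alcohol: 14 with PhSe on C3 trans to the C2 hydroxyl | OC[C@]1(OCc2ccccc2)[C@H](O)[C@@H]([Se]c2ccccc2)C[C@@H](OC(=O)c2ccccc2)[C@@H]1O
F6 | step 3 | methyl 1-(benzoyloxy)cyclohexa-2,5-diene-1-carboxylate | COC(=O)C1(OC(=O)c2ccccc2)C=CCC=C1
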